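**Retrosynthetic overview**

1. Cadiolide A (10) comes from its tri-O-methyl ether 9 by one global BBr3 demethylation; the methyl ethers keep the phenols from competing for the alkylating agent.
2. 9 comes from aroylacetic acid 5, phenacyl bromide 4 and 4-methoxybenzaldehyde 6, joined in one flask around the furan-2(5H)-one ring (O1, C2 carbonyl, C3 aroyl, C4 aryl, C5 benzylidene): carboxylate alkylation makes O1–C5, intramolecular Knoevenagel condensation makes C3=C4 and closes the ring (the only ring formed in the route), and a vinylogous Knoevenagel condensation then makes the exocyclic C5=CH bond.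
3. Enabling feature: C3 lies between the lactone carbonyl C2 and the exocyclic aroyl carbonyl, so it is the doubly activated CH2 of a β-keto acid, while aryl-bearing C4 and its neighbour C5 are the carbonyl carbon and α-carbon of an aryl ketone; once the ring exists, C5–H2 is the γ-position of a 3-acylbutenolide whose anion is an aromatic 2-oxidofuran.
4. 5 and 4 both derive from one ketone, 3 (from 4'-hydroxyacetophenone 1 by ring dibromination and O-methylation): enolate carboxylation with CO2 gives 5 (CO2 becomes C2 and O1), α-bromination gives 4.

Key step: step 5

Assumption: the three phenols are carried as methyl ethers throughout, because free phenoxides would be alkylated by the phenacyl bromide and would deactivate the aldehyde; ring positions are cited as in furan-2(5H)-one.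

**Route**

Step 1
Reactants: 1 4'-hydroxyacetophenone
Product: 2 1-(3,5-dibromo-4-hydroxyphenyl)ethan-1-one
Conditions: Br2 (2.05 equiv), NaOAc (2.2 equiv), AcOH, 15 °C to rt
Reagents that add atoms: bromine, BrBr
Why: Electrophilic aromatic bromination, in which the phenol OH directs both bromines ortho to itself (para is blocked by the acetyl group) and the acetate buffer keeps acid-catalysed enolisation, and with it side-chain bromination, slow.

Step 2
Reactants: 2 1-(3,5-dibromo-4-hydroxyphenyl)ethan-1-one
Product: 3 1-(3,5-dibromo-4-methoxyphenyl)ethan-1-one
Conditions: MeI (1.5 equiv), K2CO3 (2 equiv), DMF, rt to 40 °C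
Reagents that add atoms: iodomethane, CI
Why: Williamson ether synthesis, in which the acidic 2,6-dibromophenol is fully ionised by K2CO3 and the small electrophile MeI tolerates the two flanking bromines, while the carbonate is too weak to enolise the ketone.

Step 3
Reactants: 3 1-(3,5-dibromo-4-methoxyphenyl)ethan-1-one
Product: 4 2-bromo-1-(3,5-dibromo-4-methoxyphenyl)ethan-1-one
Conditions: CuBr2 (2.1 equiv), EtOAc/CHCl3 (1:1), reflux
Reagents that add atoms: CuBr2 (copper dibromide), [Cu+2].[Br-].[Br-]
Why: α-Bromination of an aryl methyl ketone through its enol with CuBr2, a heterogeneous reagent that should stop at the monobromide, while the already dibrominated, deactivated ring is not attacked.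

Step 4
Reactants: 3 1-(3,5-dibromo-4-methoxyphenyl)ethan-1-one
Product: 5 3-(3,5-dibromo-4-methoxyphenyl)-3-oxopropanoic acid
Conditions: LiN(SiMe3)2 (1.05 equiv), THF, −78 °C; CO2 (g, excess), −78 to −20 °C; then 1 M HCl, 0 °C (acid/base extraction, kept below 25 °C)
Reagents that add atoms: carbon dioxide, O=C=O
Why: Carboxylation of a kinetically formed lithium ketone enolate with CO2 to the β-keto acid, with a hindered amide base that should neither exchange the aryl bromides nor metalate the ring at −78 °C, and cold acidification to deliver the acid before it decarboxylates.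

Step 5
Reactants: 5 3-(3,5-dibromo-4-methoxyphenyl)-3-oxopropanoic acid; 4 2-bromo-1-(3,5-dibromo-4-methoxyphenyl)ethan-1-one; 6 4-methoxybenzaldehyde
Product: 9 tri-O-methylcadiolide A, via phenacyl keto ester 7 (not isolated), via 5H-furanone 8 (not isolated)
Conditions: 5, 4 (1.0 equiv), Et3N (1.05 equiv), MeCN, 0 °C to rt; then Et3N (1.5 equiv), 4 Å MS, rt to 40 °C; then 6 (1.2 equiv), piperidine (0.5 equiv), 50 °C; one flask, no isolation
Reagents that add atoms: none
Why: Et3N turns 5 into its carboxylate, which displaces bromide from the phenacyl carbon of 4 (SN2, the O1–C5 bond) to give 7; further Et3N enolises the doubly activated methylene of 7, which adds to the neighbouring aryl ketone and loses water by E1cB (intramolecular Knoevenagel condensation, the C3=C4 bond) to give 8, and piperidine then deprotonates C5–H2 of 8 to an aromatic 2-oxidofuran dienolate that adds to 6 through C5 and loses water to give 9. The closest known reaction types are the one-flask carboxylate alkylation/intramolecular aldol condensation of arylacetic acids with phenacyl bromides to 3,4-diarylfuran-2(5H)-ones, the Et3N-mediated Knoevenagel closure of β-keto esters of α-hydroxy ketones to 3-acylbutenolides, and the amine-mediated vinylogous aldol condensation of such furanones with aryl aldehydes. The furanone ring closes by a 5-exo-trig aldol addition (enolexo mode) of C3 onto the C4 carbonyl. No stereocentre is formed; the only stereo-element, the exocyclic C5=CH bond, should come out Z under thermodynamic control (reversible amine addition and E1cB elimination), because the E isomer would press the anisyl ring against the C4 aryl ring whereas the Z isomer places it beside the ring oxygen. The step needs O- rather than C-alkylation, secured by using one equivalent of a tertiary amine so that only the carboxylate (no methylene anion) is present while 4 is consumed; it needs C3 and not the phenacyl CH2 as the ring-closing nucleophile, secured by the far higher acidity of the 1,3-dicarbonyl methylene; and it needs 6 to meet only 8, secured by adding 6 last, which excludes decarboxylative condensation of 5 with 6 and intermolecular Knoevenagel reaction of 7.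

Step 6
Reactants: 9 tri-O-methylcadiolide A
Product: 10 cadiolide A
Conditions: BBr3 (8 equiv), CH2Cl2, −78 °C to rt; then ice/H2O
Reagents that add atoms: none
Why: BBr3 ether cleavage (bromide attacks the O-methyl groups of the boron-complexed ethers in an SN2 sense), to which the enol lactone, the diaryl ketone, the aryl bromides and the thermodynamically preferred Z-alkene should be inert, so that all three phenols are released in one operation.

**Compound list**

1 | 4'-hydroxyacetophenone | CC(=O)c1ccc(O)cc1 | starting material
2 | 1-(3,5-dibromo-4-hydroxyphenyl)ethan-1-one | CC(=O)c1cc(Br)c(O)c(Br)c1 | intermediate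
3 | 1-(3,5-dibromo-4-methoxyphenyl)ethan-1-one | CC(=O)c1cc(Br)c(OC)c(Br)c1 | intermediate
4 | 2-bromo-1-(3,5-dibromo-4-methoxyphenyl)ethan-1-one | BrCC(=O)c1cc(Br)c(OC)c(Br)c1 | intermediate
5 | 3-(3,5-dibromo-4-methoxyphenyl)-3-oxopropanoic acid | OC(=O)CC(=O)c1cc(Br)c(OC)c(Br)c1 | intermediate
6 | 4-methoxybenzaldehyde | COc1ccc(C=O)cc1 | starting material
7 | phenacyl keto ester, 2-(3,5-dibromo-4-methoxyphenyl)-2-oxoethyl 3-(3,5-dibromo-4-methoxyphenyl)-3-oxopropanoate (not isolated) | COc1c(Br)cc(cc1Br)C(=O)CC(=O)OCC(=O)c1cc(Br)c(OC)c(Br)c1 | intermediate
8 | 5H-furanone, 3-(3,5-dibromo-4-methoxybenzoyl)-4-(3,5-dibromo-4-methoxyphenyl)furan-2(5H)-one (not isolated) | O=C1OCC(c2cc(Br)c(OC)c(Br)c2)=C1C(=O)c1cc(Br)c(OC)c(Br)c1 | intermediate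
9 | tri-O-methylcadiolide A, (5Z)-3-(3,5-dibromo-4-methoxybenzoyl)-4-(3,5-dibromo-4-methoxyphenyl)-5-[(4-methoxyphenyl)methylidene]furan-2(5H)-one | O=C1O/C(=C\c2ccc(OC)cc2)C(c2cc(Br)c(OC)c(Br)c2)=C1C(=O)c1cc(Br)c(OC)c(Br)c1 | intermediate
10 | cadiolide A, (5Z)-3-(3,5-dibromo-4-hydroxybenzoyl)-4-(3,5-dibromo-4-hydroxyphenyl)-5-[(4-hydroxyphenyl)methylidene]furan-2(5H)-one | O=C1O/C(=C\c2ccc(O)cc2)C(c2cc(Br)c(O)c(Br)c2)=C1C(=O)c1cc(Br)c(O)c(Br)c1 | target

**Step count**

Total step count: 6. Longest linear sequence: 5 steps (steps 1, 2, 4, 5, 6; the branch through step 3 is equally long up to the key step).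

**Steps most likely to fail**

Step 5. The carboxylate of 5 may lose CO2 before it is alkylated, the keto ester may be C-alkylated once free base is present, and the last condensation may stall in the salt- and water-laden mixture. The fallback sets out from 4 and 3 and comes back at 9; it makes the ring C–O bond at the acyl carbon instead and never exposes acid 5 to base. 4 is heated with HCO2Na in aqueous EtOH to give, by formate displacement and solvolysis in the same flask, 1-(3,5-dibromo-4-methoxyphenyl)-2-hydroxyethan-1-one F1. 3 is condensed with dimethyl carbonate (NaH, THF, reflux; Claisen condensation) to methyl 3-(3,5-dibromo-4-methoxyphenyl)-3-oxopropanoate F2. F1 and F2 are heated in toluene at reflux with distillation of MeOH (DMAP cat.), the aroylacetyl group passing to the alcohol through the aroylketene, which should give 7, now isolated. Et3N in MeCN closes 7 to 8, and 8 is condensed separately with 6 (piperidine, MeOH, rt) to give 9.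

Step 4. Proton transfer from the newly formed β-keto carboxylate to unreacted enolate may stall the carboxylation, and CO2 may be lost again during acidification and isolation. The fallback sets out from 3 and comes back at 5. Claisen condensation of 3 with diethyl carbonate (NaH, THF, reflux) should give ethyl 3-(3,5-dibromo-4-methoxyphenyl)-3-oxopropanoate F3, a stable, purifiable ester. Saponification (1 M NaOH, rt; then cold HCl, 0 °C) releases 5 directly before use.

Step 6. Cleavage of the two flanked, weakly Lewis-basic dibromoanisole ethers may remain incomplete, and forcing it may bring HBr-promoted Z/E equilibration or opening of the enol lactone. The fallback sets out from 9 and comes back at 10; it is a staged deprotection on a different principle, nucleophilic dealkylation driven by the leaving-group quality of the 2,6-dibromo-4-acylphenoxides. LiCl (excess) in DMF at 110 °C should remove only the two activated methyl groups by SN2 attack of chloride and give (5Z)-3-(3,5-dibromo-4-hydroxybenzoyl)-4-(3,5-dibromo-4-hydroxyphenyl)-5-[(4-methoxyphenyl)methylidene]furan-2(5H)-one F4. The remaining unhindered, electron-rich anisyl ether is the one that complexes BBr3 best and is then cleaved by a short, cold BBr3 treatment (CH2Cl2, −78 to 0 °C) to give 10.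

**Further compounds**

F1 | step 5 | 1-(3,5-dibromo-4-methoxyphenyl)-2-hydroxyethan-1-one | OCC(=O)c1cc(Br)c(OC)c(Br)c1
F2 | step 5 | methyl 3-(3,5-dibromo-4-methoxyphenyl)-3-oxopropanoate | COC(=O)CC(=O)c1cc(Br)c(OC)c(Br)c1
F3 | step 4 | ethyl 3-(3,5-dibromo-4-methoxyphenyl)-3-oxopropanoate | CCOC(=O)CC(=O)c1cc(Br)c(OC)c(Br)c1
F4 | step 6 | (5Z)-3-(3,5-dibromo-4-hydroxybenzoyl)-4-(3,5-dibromo-4-hydroxyphenyl)-5-[(4-methoxyphenyl)methylidene]furan-2(5H)-one | O=C1O/C(=C\c2ccc(OC)cc2)C(c2cc(Br)c(O)c(Br)c2)=C1C(=O)c1cc(Br)c(O)c(Br)c1
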